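Dielsianone is traced back to a chroman whose ring A (C4a, C5, C6, C7, C8, C8a) is built rather than bought. Its C5–OH para to C8–OMe, with O1 on C8a and hydrogen on C7, is the signature of a Dötz benzannulation: a dihydropyranyl(methoxy)carbene complex of chromium, a terminal alkyne and one CO ligand merge, forming C7–C8, C5–C6 and C4a–C5 and placing all five ring substituents in one operation. The precursors are the Fischer carbene made from lithiated 2,2-dimethyl-3,4-dihydro-2H-pyran and the TBS ether of 1-(4-methoxyphenyl)but-3-yn-2-ol. Desilylation, stepwise oxidation of the two-carbon bridge to the benzil and a final C3–C4 dehydrogenation finish the route.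

Key step: step 5

Assumption: the target is achiral; the only stereocenter carried on the route (the side-chain carbinol carbon) is used as the racemate and is erased by oxidation in step 7.

Step 1
Reactants: 1 acrolein; 2 isobutene
Product: 3 2,2-dimethyl-3,4-dihydro-2H-pyran
Conditions: neat (excess 2), hydroquinone (cat.), steel autoclave, 200 °C
Reagents that add atoms: none
Why: Thermal inverse-electron-demand hetero-Diels–Alder reaction of acrolein as 1-oxadiene with the 1,1-disubstituted alkene; oxygen bonds to the more substituted alkene carbon, which puts the gem-dimethyl group next to O, and no stereocenter arises.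

Step 2
Reactants: 3 2,2-dimethyl-3,4-dihydro-2H-pyran; 4 chromium hexacarbonyl Cr(CO)6
Product: 7 pentacarbonyl[(6,6-dimethyl-5,6-dihydro-4H-pyran-2-yl)(methoxy)methylidene]chromium, via vinyllithium 5 (not isolated), via lithium acylchromate 6 (not isolated)
Conditions: t-BuLi (0.95 equiv), THF, −78 to 0 °C; Cr(CO)6, Et2O, 0 °C to rt; MeOTf, CH2Cl2, 0 °C
Reagents that add atoms: methyl trifluoromethanesulfonate (MeOTf), COS(=O)(=O)C(F)(F)F
Why: Fischer carbene synthesis: α-lithiation of the cyclic enol ether at the vinylic C–H next to oxygen, addition of the vinyllithium to a CO ligand and O-methylation of the acylchromate; a slight deficit of t-BuLi keeps it from adding to Cr(CO)6 itself.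

Step 3
Reactants: 8 2-(4-methoxyphenyl)acetaldehyde
Product: 9 1-(4-methoxyphenyl)but-3-yn-2-ol (racemic)
Conditions: ethynylmagnesium bromide (1.3 equiv), THF, −78 to 0 °C; then H2O
Reagents that add atoms: ethynylmagnesium bromide, C#C[Mg]Br
Why: Grignard 1,2-addition of the alkynyl reagent to the aldehyde at low temperature should outrun enolization of the arylacetaldehyde; the carbinol stereocenter forms without control (racemate) and is removed in step 7.

Step 4
Reactants: 9 1-(4-methoxyphenyl)but-3-yn-2-ol (racemic)
Product: 10 tert-butyl{[1-(4-methoxyphenyl)but-3-yn-2-yl]oxy}dimethylsilane (racemic)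
Conditions: TBSCl, imidazole, DMF, rt
Reagents that add atoms: tert-butyldimethylsilyl chloride (TBSCl), CC(C)(C)[Si](C)(C)Cl
Why: Standard imidazole-mediated O-silylation; the silyl cap is needed because a free propargylic OH would trap the vinylketene of step 5 as a lactone.

Step 5
Reactants: 7 pentacarbonyl[(6,6-dimethyl-5,6-dihydro-4H-pyran-2-yl)(methoxy)methylidene]chromium; 10 tert-butyl{[1-(4-methoxyphenyl)but-3-yn-2-yl]oxy}dimethylsilane (racemic)
Product: 12 6-[1-(tert-butyldimethylsilyloxy)-2-(4-methoxyphenyl)ethyl]-8-methoxy-2,2-dimethylchroman-5-ol (racemic), via tricarbonylchromium arene complex 11 (not isolated)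
Conditions: 10 (1.5 equiv), degassed THF, 50 °C, Ar; then air, Et2O, rt
Reagents that add atoms: none
Why: Thermal loss of one CO from 7 frees a site for the alkyne, which inserts into the Cr=C bond with its CH terminus on the carbene carbon (C7–C8), and CO insertion then gives a chromium-bound vinylketene (C5–C6). Ring A closes by 6π-electrocyclization of this dienylketene onto the β-carbon of the dihydropyran (C4a–C5); tautomerization of the cyclohexadienone gives the Cr(CO)3-bound phenol 11, which air demetalates to 12. The closest known reaction type is the Dötz benzannulation of alkenyl(alkoxy)carbene complexes of chromium with terminal alkynes, including dihydropyranyl carbenes that give chromans. No stereocenter is created; the carbinol carbon of 10 is a racemic spectator and the diastereomers of 11 converge on demetalation. The step needs regioselective alkyne insertion, secured sterically by the terminal alkyne: the branched siloxyalkyl group avoids the carbene carbon and ends at C6 next to the new OH, leaving H at C7. It also needs phenol formation in preference to five-membered-ring or lactone products, which the alkenyl carbene in THF and the silylated propargylic oxygen should ensure, while air (not a stronger oxidant) keeps the hydroquinone monoether from going on to the quinone.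

Step 6
Reactants: 12 6-[1-(tert-butyldimethylsilyloxy)-2-(4-methoxyphenyl)ethyl]-8-methoxy-2,2-dimethylchroman-5-ol (racemic)
Product: 13 6-[1-hydroxy-2-(4-methoxyphenyl)ethyl]-8-methoxy-2,2-dimethylchroman-5-ol (racemic)
Conditions: TBAF, AcOH (1 equiv each), THF, 0 °C to rt
Reagents that add atoms: none
Why: Fluoride-driven cleavage of the Si–O bond; the acetic acid buffer keeps the electron-rich phenol protonated, which should suppress air oxidation and o-quinone methide formation.

Step 7
Reactants: 13 6-[1-hydroxy-2-(4-methoxyphenyl)ethyl]-8-methoxy-2,2-dimethylchroman-5-ol (racemic)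
Product: 14 1-(5-hydroxy-8-methoxy-2,2-dimethylchroman-6-yl)-2-(4-methoxyphenyl)ethan-1-one
Conditions: activated MnO2 (excess), CH2Cl2, rt
Reagents that add atoms: none
Why: Selective MnO2 oxidation of a benzylic (o-hydroxybenzylic) alcohol under neutral conditions; the ketone formed is hydrogen-bonded to C5–OH, which deactivates ring A toward further oxidation, and the stereocenter disappears.

Step 8
Reactants: 14 1-(5-hydroxy-8-methoxy-2,2-dimethylchroman-6-yl)-2-(4-methoxyphenyl)ethan-1-one
Product: 15 1-(5-hydroxy-8-methoxy-2,2-dimethylchroman-6-yl)-2-(4-methoxyphenyl)ethane-1,2-dione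
Conditions: SeO2 (1.5 equiv), 1,4-dioxane/H2O, reflux
Reagents that add atoms: selenium dioxide SeO2, O=[Se]=O
Why: Riley oxidation of the deoxybenzoin methylene, which is activated both by the ketone and by the anisyl ring, should give the benzil well before the chroman C4 methylene is touched.

Step 9
Reactants: 15 1-(5-hydroxy-8-methoxy-2,2-dimethylchroman-6-yl)-2-(4-methoxyphenyl)ethane-1,2-dione
Product: 16 dielsianone, 1-(5-hydroxy-8-methoxy-2,2-dimethyl-2H-chromen-6-yl)-2-(4-methoxyphenyl)ethane-1,2-dione
Conditions: DDQ (1.2 equiv), dry 1,4-dioxane, reflux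
Reagents that add atoms: none
Why: DDQ dehydrogenation: hydride abstraction from benzylic C4, assisted by the ortho C5–OH and by O1, followed by loss of a C3 proton gives the 2,2-dimethyl-2H-chromene, as established for 5-hydroxy-6-acyl-2,2-dimethylchromans; the chelated phenol and the diketone should be inert.

Compound list
1 | acrolein | C=CC=O | starting material
2 | isobutene | C=C(C)C | starting material
3 | 2,2-dimethyl-3,4-dihydro-2H-pyran | CC1(C)CCC=CO1 | intermediate
4 | chromium hexacarbonyl Cr(CO)6 | O=C=[Cr](=C=O)(=C=O)(=C=O)(=C=O)=C=O | starting material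
5 | (6,6-dimethyl-5,6-dihydro-4H-pyran-2-yl)lithium | [Li]C1=CCCC(C)(C)O1 | intermediate
6 | lithium pentacarbonyl[(6,6-dimethyl-5,6-dihydro-4H-pyran-2-yl)(oxido)methylidene]chromate | [Li+].[O-]C(C1=CCCC(C)(C)O1)=[Cr](=C=O)(=C=O)(=C=O)(=C=O)=C=O | intermediate
7 | pentacarbonyl[(6,6-dimethyl-5,6-dihydro-4H-pyran-2-yl)(methoxy)methylidene]chromium | COC(C1=CCCC(C)(C)O1)=[Cr](=C=O)(=C=O)(=C=O)(=C=O)=C=O | intermediate
8 | 2-(4-methoxyphenyl)acetaldehyde | COc1ccc(CC=O)cc1 | starting material
9 | 1-(4-methoxyphenyl)but-3-yn-2-ol (racemic) | C#CC(O)Cc1ccc(OC)cc1 | intermediate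
10 | tert-butyl{[1-(4-methoxyphenyl)but-3-yn-2-yl]oxy}dimethylsilane (racemic) | C#CC(Cc1ccc(OC)cc1)O[Si](C)(C)C(C)(C)C | intermediate
11 | tricarbonylchromium complex of 12, Cr(CO)3 η6-bound to ring A (racemic, mixture of diastereomers; the η6 bond is not encoded in the SMILES) | COc1ccc(CC(O[Si](C)(C)C(C)(C)C)c2cc(OC)c3c(c2O)CCC(C)(C)O3)cc1.O=C=[Cr](=C=O)=C=O | intermediate
12 | 6-[1-(tert-butyldimethylsilyloxy)-2-(4-methoxyphenyl)ethyl]-8-methoxy-2,2-dimethylchroman-5-ol (racemic) | COc1ccc(CC(O[Si](C)(C)C(C)(C)C)c2cc(OC)c3c(c2O)CCC(C)(C)O3)cc1 | intermediate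
13 | 6-[1-hydroxy-2-(4-methoxyphenyl)ethyl]-8-methoxy-2,2-dimethylchroman-5-ol (racemic) | COc1ccc(CC(O)c2cc(OC)c3c(c2O)CCC(C)(C)O3)cc1 | intermediate
14 | 1-(5-hydroxy-8-methoxy-2,2-dimethylchroman-6-yl)-2-(4-methoxyphenyl)ethan-1-one | COc1ccc(CC(=O)c2cc(OC)c3c(c2O)CCC(C)(C)O3)cc1 | intermediate
15 | 1-(5-hydroxy-8-methoxy-2,2-dimethylchroman-6-yl)-2-(4-methoxyphenyl)ethane-1,2-dione | COc1ccc(C(=O)C(=O)c2cc(OC)c3c(c2O)CCC(C)(C)O3)cc1 | intermediate
16 | dielsianone, 1-(5-hydroxy-8-methoxy-2,2-dimethyl-2H-chromen-6-yl)-2-(4-methoxyphenyl)ethane-1,2-dione (achiral) | COc1ccc(C(=O)C(=O)c2cc(OC)c3c(c2O)C=CC(C)(C)O3)cc1 | target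

Total step count: 9
Longest linear sequence: 7 steps (steps 1, 2, 5, 6, 7, 8, 9; the alkyne branch, steps 3 and 4, joins at step 5)

Steps most likely to fail

Step 5. Alkyne insertion may be slow next to the branched propargylic carbon, so that the alkyne oligomerizes. The chromium-bound o-hydroxybenzylic silyl ether may also ionize, losing silanol through an o-quinone methide during annulation or demetalation. The fallback sets out from 7 and carries only a robust acetal through the annulation, attaching the anisylmethyl unit afterwards. Benzannulation of 7 with commercial 3,3-diethoxyprop-1-yne (THF, 50 °C) should give the tricarbonylchromium complex of the acetal phenol F1, which is not isolated. Air demetalation should release 6-(diethoxymethyl)-8-methoxy-2,2-dimethylchroman-5-ol F2. Mild hydrolysis (PPTS, acetone/H2O, rt) should give 5-hydroxy-8-methoxy-2,2-dimethylchroman-6-carbaldehyde F3. Addition of 4-methoxybenzylmagnesium chloride (2.2 equiv, THF, −78 to 0 °C; the first equivalent is consumed by the phenol) should give the diol. The fallback comes back to the route at 13.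

Step 8. Selenium dioxide may stall at the α-hydroxy ketone, attack the chroman C4 methylene, or over-oxidize the phenolic ring. The fallback sets out from 14 and introduces the second oxygen as nitrogen first. Acid-catalysed nitrosation of the active methylene (isoamyl nitrite, HCl, Et2O/THF, 0 °C) should give 2-(hydroxyimino)-1-(5-hydroxy-8-methoxy-2,2-dimethylchroman-6-yl)-2-(4-methoxyphenyl)ethan-1-one F4. Transoximation to formaldehyde (aq. HCHO, HCl, THF, rt) should then release the diketone. The fallback comes back to the route at 15.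

Step 9. Hydride abstraction from C4 may be too slow on the acyl-deactivated ring, and forcing conditions may bring oxidative degradation of the hydroquinone monoether. The fallback sets out from 15 and replaces hydride abstraction by radical bromination and elimination. Acetylation (Ac2O, pyridine, DMAP, rt) should give 8-methoxy-6-[2-(4-methoxyphenyl)-2-oxoacetyl]-2,2-dimethylchroman-5-yl acetate F5. Wohl–Ziegler bromination at C4, the only benzylic methylene left (NBS, AIBN cat., PhCF3, 80 °C), should give 4-bromo-8-methoxy-6-[2-(4-methoxyphenyl)-2-oxoacetyl]-2,2-dimethylchroman-5-yl acetate F6 (racemic, not isolated). Elimination of HBr with Et3N in the same pot should give 8-methoxy-6-[2-(4-methoxyphenyl)-2-oxoacetyl]-2,2-dimethyl-2H-chromen-5-yl acetate F7. Brief methanolysis (K2CO3 cat., MeOH, 0 °C) should free the phenol. The fallback comes back to the route at 16.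

Further compounds
F1 | step 5 | tricarbonylchromium complex of F2, Cr(CO)3 η6-bound to ring A (η6 bond not encoded) | CCOC(OCC)c1cc(OC)c2c(c1O)CCC(C)(C)O2.O=C=[Cr](=C=O)=C=O
F2 | step 5 | 6-(diethoxymethyl)-8-methoxy-2,2-dimethylchroman-5-ol | CCOC(OCC)c1cc(OC)c2c(c1O)CCC(C)(C)O2
F3 | step 5 | 5-hydroxy-8-methoxy-2,2-dimethylchroman-6-carbaldehyde | O=Cc1cc(OC)c2c(c1O)CCC(C)(C)O2
F4 | step 8 | 2-(hydroxyimino)-1-(5-hydroxy-8-methoxy-2,2-dimethylchroman-6-yl)-2-(4-methoxyphenyl)ethan-1-one (oxime geometry not defined) | COc1ccc(C(=NO)C(=O)c2cc(OC)c3c(c2O)CCC(C)(C)O3)cc1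
F5 | step 9 | 8-methoxy-6-[2-(4-methoxyphenyl)-2-oxoacetyl]-2,2-dimethylchroman-5-yl acetate | COc1ccc(C(=O)C(=O)c2cc(OC)c3c(c2OC(C)=O)CCC(C)(C)O3)cc1
F6 | step 9 | 4-bromo-8-methoxy-6-[2-(4-methoxyphenyl)-2-oxoacetyl]-2,2-dimethylchroman-5-yl acetate (racemic) | COc1ccc(C(=O)C(=O)c2cc(OC)c3c(c2OC(C)=O)C(Br)CC(C)(C)O3)cc1
F7 | step 9 | 8-methoxy-6-[2-(4-methoxyphenyl)-2-oxoacetyl]-2,2-dimethyl-2H-chromen-5-yl acetate | COc1ccc(C(=O)C(=O)c2cc(OC)c3c(c2OC(C)=O)C=CC(C)(C)O3)cc1
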